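**Remark on the chemistry:** the target has no stereocentre; the only stereochemical element in the route is the E geometry of the enoate in 3 and 5, which disappears on aromatisation. Compounds 1, 2, 6, 18 and 21 are taken as purchased.

## Analysis of the target

The target 30 is a linear tridepside: three benzene rings joined head to tail by two aryl ester bonds, with no ring fusion and no stereocentre. Ring A is a 2,3,4-trimethoxy-6-methylbenzoyl group. Ring B is a 2-hydroxy-6-methylbenzoyl group that carries ring A on O-4, and ring C is 2-hydroxy-6-methylbenzoic acid that carries ring B on O-4. Rings B and C are therefore the same 2,4-dioxygenated 6-methylbenzoate, used once as acyl donor and once as phenol acceptor. The sensitive groups are the two aryl esters, which hydroxide, alkoxide or a free phenoxide cleave or scramble, the salicylic acid of ring C, which decarboxylates in hot acid, and the electron-rich C3 and C5 positions of rings B and C. The difficulty is differentiation rather than skeleton: every carbonyl is flanked by two ortho substituents, each of rings B and C has two phenolic oxygens with different roles, and ring B must have its carboxyl freed while O-2 stays protected. The strategy rests on the pattern of rings B and C: carboxyl at C1, oxygen at C2 and C4, hydrogen at C3 and C5, methyl at C6. This is the pattern obtained when a four-carbon vinylketene (C2, C5, C6, C1) is joined to the two carbons of an ynol ether (C3, C4), with O-2 arriving as a free chelated phenol and O-4 as an ether.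

## Retrosynthetic reasoning

**30 from 29.** The last operation removes only benzyl groups, the ether on O-2 of ring B and the ester of ring C, by hydrogenolysis. Aryl esters survive hydrogenolysis but not base or strong acid, so every protecting group that remains at the end is a benzyl group.

**29 from 24 and 27.** The ester C(=O)–O bond between rings A and B is cut. Ring A is the simplest piece and has no sensitive group, so it is attached last, as acid chloride 28 made from 24. The forward acylation has to choose the free 4-hydroxyl of ring B in 27 over the 2-hydroxyl of ring C, which is hydrogen-bonded to its neighbouring ester and shielded by it.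

**27 from 26.** O-4 of ring B is revealed from a tert-butyl ether. This group is chosen because it survives the aqueous base and the acylation on the way to 26, and leaves under acid that benzyl ethers, benzyl esters and aryl esters tolerate.

**26 from 20 and 17.** The ester bond between rings B and C is cut. Ring B leaves its ring synthesis as a benzyl ester, and freeing that carboxyl beside an O-2 benzyl ether requires hydrolysis, which is possible only while no depside ester exists. Ring B therefore enters as the free acid 20, activated as 25, and the chain grows from ring C towards ring A.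

**20 and 17 from 16.** Both building blocks come from one arene. Acid removes the tert-butyl group of 16 to give 17. O-Benzylation with 18 gives 19, and hydrolysis of its ester gives 20. One ring synthesis thus serves two rings.

**16 from 5 and 11.** Ring C (and ring B) is cut at C1–C2, C2–C3 and C4–C5; the C5–C6 bond arises in the same operation by migration. This cut is chosen because the vinylketene derived from 5 and the ynol ether 11 carry exactly the substituents of the ring, and because the two oxygens emerge already differentiated. The forward reaction has to deliver the ether oxygen at C4 and the hydroxyl at C2, and not the reverse.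

**5 from 3, and 3 from 1 and 2.** The diazo group is introduced at the acetyl methyl of 3 by diazo transfer, and the trisubstituted alkene of 3 is cut into the dione 1 and the ylide 2. This gives the precursor in two steps with the E geometry set by a stabilised ylide.

**11 from 8, and 8 from 6.** The triple bond is made by double elimination from the dichlorovinyl ether 8, which comes from 6 by elimination and addition of tert-butoxide.

**24 from 22, and 22 from 21.** The carboxyl carbon of ring A is cut off. Compound 21 already holds the three methoxy groups and the methyl, and its two free positions are equivalent, so bromination to 22 and carboxylation via 23 is unambiguous.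

## Alternatives that were turned down

**Alternative 1:** The inner ester is cut at two bonds at once, the ring B C1–carbonyl bond and the carbonyl–oxygen bond to ring C, so that the carbonyl carbon comes from carbon monoxide A3. The forward key step is a palladium-catalysed aryloxycarbonylation: aryl bromide A2 (ring A already on O-4 of ring B, O-2 as a methoxymethyl ether), A3 and phenol 17 combine to tridepside A1.
- For it: it is the most convergent way to the B–C link. Ring B needs no carboxyl group, so the protect, hydrolyse and activate sequence (steps 7, 8 and 11 here) disappears, and no doubly ortho-substituted acid has to be activated.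
- Against it: oxidative addition must occur at a carbon flanked by a methyl and an alkoxy group, and the hindered acyl–palladium intermediate must be captured by a weakly nucleophilic phenoxide. The base and heat this needs are the conditions under which the phenoxide of 17 transesterifies the aryl ester of A2 and both aryl esters of A1. A2 also requires bromination between the methyl group and an oxygen, which is not the preferred site, and the methoxymethyl group adds an acidic deprotection.
- Comparison: Alternative 1 is stronger on step count and convergence. The chosen route offers substitution patterns fixed by ring construction, ester formation by ordinary acyl substitution, and its uncertain step placed early on small molecules instead of late on an advanced fragment.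

**Alternative 2:** Ring C is cut at C1–C6 and C3–C4 at the oxidation level of a cyclohexane-1,3-dione. The forward key step is conjugate addition of the enolate of benzyl acetoacetate A5 to benzyl crotonate A6 (C1–C6), followed by Dieckmann-type closure of the acetoacetate methyl carbon onto the crotonate ester (C3–C4), giving dione ester A4. The ring would be O-acylated and dehydrogenated late.
- For it: two cheap components give all six ring carbons and every substituent of ring C in one flask, with no diazo compound, no photochemistry and no volatile ynol ether. As a supply of the ring C skeleton it is shorter and easier to scale than steps 1 to 6.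
- Against it: A4 is one oxidation level short, and its two stereocentres are made only to be destroyed. Acylation of a cyclic 1,3-dione gives an enol ester, which is itself an acyl donor prone to oxygen-to-carbon shift, and no chelate decides which oxygen is acylated. The late dehydrogenation needs a halogen or quinone oxidant in the presence of rings A and B, whose free positions ortho and para to oxygen are attacked first.
- Comparison: if A4 is aromatised at once it delivers 17 more cheaply than the chosen route, and on that point it is stronger. It then gives nothing for ring B, which needs O-4 masked while O-2 is benzylated and the ester hydrolysed. The annulation gives 16, aromatic from the outset with O-4 as an acid-labile ether and O-2 free, so 17 and 20 both come from one compound.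

**Alternative 3:** Ring A is cut at C1–C2 and C5–C6 and built last on the finished depside. The forward key step is a Diels–Alder reaction of the tetraoxygenated ketene acetal diene A8 with the but-2-ynoate ester A9 of the ring B–ring C phenol. The adduct aromatises by 1,4-elimination of one acetal alkoxy group to give A7, with a 2,4-dihydroxy-3-methoxy ring A; two O-methylations and hydrogenolysis would follow.
- For it: the polarisation of the diene controls the regiochemistry reliably, and the ring A oxygenation could be varied late.
- Against it: ring A is the one ring that can be bought nearly complete, since 21 lacks only the carboxyl carbon, so building it by cycloaddition gains nothing. A8 is hydrolytically fragile and needs several steps, and a β-methyl ynoate is a sluggish dienophile that needs heat. A9 is an activated aryl ester that the silyl ketene acetal can acylate. Afterwards two phenols, one of them chelated, must be methylated with base in the presence of two depside esters. Rings B and C still have to be made and differentiated by other means.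
- Comparison: Alternative 3 is equal in regiocontrol and better only for analogue work on ring A. The chosen strategy spends its ring-forming step on rings B and C, where the differentiation of the oxygens is decided, and obtains ring A in two steps from 21.

Key step: step 5

## Route

**Step 1**
Reactants: 1 butane-2,3-dione; 2 benzyl (triphenylphosphoranylidene)acetate
Product: 3 benzyl (E)-3-methyl-4-oxopent-2-enoate
Conditions: 1 (3 equiv), CH2Cl2, 0 °C to rt, slow addition of 2
Reagents that add atoms: none
Why: Wittig olefination; the ester-stabilised ylide attacks one carbonyl of the activated 1,2-diketone and places the ester trans to the acetyl group. Excess 1 keeps the less electrophilic enone carbonyl of 3 from reacting a second time.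

**Step 2**
Reactants: 3 benzyl (E)-3-methyl-4-oxopent-2-enoate
Product: 5 benzyl (E)-5-diazo-3-methyl-4-oxopent-2-enoate, via trifluoroacetyl diketone 4 (not isolated)
Conditions: LiN(SiMe3)2, THF, −78 °C (3 added to the base); CF3CO2CH2CF3, −78 °C; aq. HCl; then MsN3, Et3N, H2O, MeCN, rt
Reagents that add atoms: methanesulfonyl azide, CS(=O)(=O)N=[N+]=[N-]
Why: Detrifluoroacetylative diazo transfer; kinetic deprotonation at the acetyl methyl (the only enolisable position next to the ketone) and C-trifluoroacetylation give 4, and the sulfonyl azide then transfers the diazo group with loss of the trifluoroacetyl group onto the sulfonamide nitrogen. Acylation of diazomethane by the unsaturated acid chloride is avoided because it fails through dipolar addition to the activated alkene; inverse addition at −78 °C limits conjugate self-addition of the enolate.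

**Step 3**
Reactants: 6 trichloroethylene
Product: 8 tert-butyl (E)-1,2-dichloroethenyl ether, via dichloroacetylene 7 (not isolated)
Conditions: KOtBu (1.2 equiv), THF, −50 °C to rt, under N2
Reagents that add atoms: potassium tert-butoxide, CC(C)(C)[O-].[K+]
Why: Base-induced elimination of HCl from 6 gives 7, which is trapped at once by anti addition of tert-butoxide and protonation; this is the standard entry to (E)-1,2-dichlorovinyl ethers. The hazardous 7 stays in solution and is never isolated.

**Step 4**
Reactants: 8 tert-butyl (E)-1,2-dichloroethenyl ether
Product: 11 tert-butoxyacetylene, via tert-butyl chloroethynyl ether 9 (not isolated), via lithium tert-butoxyacetylide 10 (not isolated)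
Conditions: n-BuLi (2.2 equiv), Et2O, −78 to −40 °C; H2O, −78 °C; volatiles distilled at reduced pressure without heating, 11 kept as an assayed solution at −20 °C
Reagents that add atoms: none
Why: The first equivalent of n-BuLi eliminates HCl to give 9, the second gives 10 by chlorine–lithium exchange, and cold protonation releases the terminal ynol ether (dichlorovinyl ether route to alkoxyacetylenes). The co-distilling 1-chlorobutane is inert in step 5, and cold handling prevents the retro-ene fragmentation that tert-butyl ynol ethers undergo on warming.

**Step 5**
Reactants: 5 benzyl (E)-5-diazo-3-methyl-4-oxopent-2-enoate; 11 tert-butoxyacetylene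
Product: 16 benzyl 4-tert-butoxy-2-hydroxy-6-methylbenzoate, via vinylketene 12 (not isolated), via 4-vinylcyclobutenone 13 (not isolated), via dienylketene 14 (not isolated), via cyclohexadienone 15 (not isolated)
Conditions: hν (254 nm, low-pressure Hg lamps, quartz), 11 (3 equiv), ClCH2CH2Cl, degassed, rt; evaporation of volatiles at ≤25 °C; then PhMe, 80 °C, dark
Reagents that add atoms: none
Why: Light expels N2 from 5 and the alkenyl group migrates to the former diazo carbon (photochemical Wolff rearrangement, forming C5–C6) to give vinylketene 12. The ketene C=C of 12 then adds the electron-rich triple bond of 11 in a (2+2) cycloaddition: the nucleophilic unsubstituted alkyne carbon bonds to the ketene carbonyl carbon (C2–C3) and the oxygen-bearing alkyne carbon to the ketene α-carbon (C4–C5), giving racemic 13. Reversible 4π electrocyclic opening of 13 gives dienylketene 14, whose isomer with the enoate arm cis to the ketene closes the six-membered ring C by thermal 6π electrocyclisation (C1–C2) to 15, and enolisation gives the phenol 16. The closest known reaction type is the second-generation Danheiser benzannulation of unsaturated diazo ketones with alkoxy- and siloxyalkynes to give resorcinol monoethers. No stereocentre remains, since those of 13 and 15 are lost on ring opening and enolisation. The step needs one regioselectivity, the orientation of the (2+2) addition, and the polarisation of the ynol ether against the electrophilic ketene carbonyl carbon secures it, placing the ether at C4 and the hydroxyl at C2. The E geometry of 5 keeps the ester carbonyl away from the ketene, so oxa-6π closure onto the ester cannot compete, and it puts the ester on the outside in the ring-closing transition state. Excess 11 is removed before heating because its retro-ene fragmentation would release ketene and acetylate the new phenol.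

**Step 6**
Reactants: 16 benzyl 4-tert-butoxy-2-hydroxy-6-methylbenzoate
Product: 17 benzyl 2,4-dihydroxy-6-methylbenzoate
Conditions: CF3CO2H, Et3SiH, CH2Cl2, 0 °C; volatiles evaporated
Reagents that add atoms: none
Why: SN1 acidolysis of the aryl tert-butyl ether; Et3SiH reduces the tert-butyl cation so that it cannot alkylate C3 or C5 of the electron-rich ring. The benzyl ester is stable to CF3CO2H at this temperature.

**Step 7**
Reactants: 16 benzyl 4-tert-butoxy-2-hydroxy-6-methylbenzoate; 18 benzyl bromide
Product: 19 benzyl 2-benzyloxy-4-tert-butoxy-6-methylbenzoate
Conditions: K2CO3, DMF, 60 °C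
Reagents that add atoms: benzyl bromide (18), BrCc1ccccc1
Why: Williamson etherification; the chelated phenol is the only acidic site and its potassium salt is alkylated in warm DMF. The aryl tert-butyl ether and the ester are inert to carbonate.

**Step 8**
Reactants: 19 benzyl 2-benzyloxy-4-tert-butoxy-6-methylbenzoate
Product: 20 2-benzyloxy-4-tert-butoxy-6-methylbenzoic acid
Conditions: KOH, DMSO–H2O, 90 °C; then aq. HCl to pH 3–4, 0 °C
Reagents that add atoms: potassium hydroxide, [K+].[OH-]
Why: Saponification of a doubly ortho-substituted benzoate with poorly solvated hydroxide in DMSO; both ethers are stable to base and no aryl ester is yet present. Cold, mild acidification avoids loss of the tert-butyl group and decarboxylation.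

**Step 9**
Reactants: 21 3,4,5-trimethoxytoluene
Product: 22 2-bromo-3,4,5-trimethoxytoluene
Conditions: NBS (1.0 equiv), MeCN, 0 °C to rt, dark
Reagents that add atoms: N-bromosuccinimide, O=C1CCC(=O)N1Br
Why: Electrophilic aromatic bromination; the two free positions of 21 are equivalent by symmetry, so one monobromide forms. A polar solvent without initiator favours ring bromination over benzylic bromination.

**Step 10**
Reactants: 22 2-bromo-3,4,5-trimethoxytoluene
Product: 24 2,3,4-trimethoxy-6-methylbenzoic acid, via aryllithium 23 (not isolated)
Conditions: n-BuLi, THF, −78 °C; CO2 (g), −78 °C to rt; aq. HCl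
Reagents that add atoms: carbon dioxide, O=C=O
Why: Bromine–lithium exchange is faster than benzylic deprotonation at −78 °C, and the aryllithium is carboxylated by CO2.

**Step 11**
Reactants: 20 2-benzyloxy-4-tert-butoxy-6-methylbenzoic acid; 17 benzyl 2,4-dihydroxy-6-methylbenzoate
Product: 26 benzyl 4-[(2-benzyloxy-4-tert-butoxy-6-methylbenzoyl)oxy]-2-hydroxy-6-methylbenzoate, via acid chloride 25 (not isolated)
Conditions: Me2C=C(Cl)NMe2 (1.1 equiv), CH2Cl2, 0 °C to rt; then 17 (1.05 equiv), Et3N, DMAP (0.1 equiv), CH2Cl2, 0 °C to rt
Reagents that add atoms: none
Why: Acyl chloride esterification; the α-chloroenamine converts the acid into 25 without releasing HCl, so the acid-labile tert-butyl ether survives. The more acidic, unchelated 4-hydroxyl of 17 is acylated under DMAP catalysis while the 2-hydroxyl stays hydrogen-bonded to the ester carbonyl.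

**Step 12**
Reactants: 26 benzyl 4-[(2-benzyloxy-4-tert-butoxy-6-methylbenzoyl)oxy]-2-hydroxy-6-methylbenzoate
Product: 27 benzyl 4-[(2-benzyloxy-4-hydroxy-6-methylbenzoyl)oxy]-2-hydroxy-6-methylbenzoate
Conditions: CF3CO2H, Et3SiH, CH2Cl2, 0 °C; volatiles evaporated
Reagents that add atoms: none
Why: The same SN1 acidolysis as in step 6; aryl ester, benzyl ether and benzyl ester are stable to CF3CO2H at 0 °C, and no nucleophile is present that could open the depside bond.

**Step 13**
Reactants: 24 2,3,4-trimethoxy-6-methylbenzoic acid; 27 benzyl 4-[(2-benzyloxy-4-hydroxy-6-methylbenzoyl)oxy]-2-hydroxy-6-methylbenzoate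
Product: 29 benzyl 4-{[2-benzyloxy-6-methyl-4-(2,3,4-trimethoxy-6-methylbenzoyloxy)benzoyl]oxy}-2-hydroxy-6-methylbenzoate, via acid chloride 28 (not isolated)
Conditions: (COCl)2, DMF (cat.), CH2Cl2, 0 °C to rt; evaporation; then 27, Et3N, DMAP (0.1 equiv), CH2Cl2, 0 °C to rt
Reagents that add atoms: none
Why: Acyl chloride formation with DMF catalysis, then DMAP-catalysed O-acylation. The free 4-hydroxyl of ring B reacts in preference to the 2-hydroxyl of ring C, which is hydrogen-bonded to the adjacent benzyl ester and shielded by it.

**Step 14**
Reactants: 29 benzyl 4-{[2-benzyloxy-6-methyl-4-(2,3,4-trimethoxy-6-methylbenzoyloxy)benzoyl]oxy}-2-hydroxy-6-methylbenzoate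
Product: 30 2-hydroxy-4-{[2-hydroxy-6-methyl-4-(2,3,4-trimethoxy-6-methylbenzoyloxy)benzoyl]oxy}-6-methylbenzoic acid (CNP0332884.0)
Conditions: H2 (1 atm), Pd/C (10%), EtOAc, rt
Reagents that add atoms: none
Why: Hydrogenolysis of the benzyl ether and the benzyl ester; aryl esters, aryl methyl ethers and the free acid are inert. No acid or base is present, so the depside links and the salicylic acid are not endangered.

## Compound list

1 | butane-2,3-dione | CC(=O)C(C)=O | starting material
2 | benzyl (triphenylphosphoranylidene)acetate | O=C(C=P(c1ccccc1)(c1ccccc1)c1ccccc1)OCc1ccccc1 | starting material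
3 | benzyl (E)-3-methyl-4-oxopent-2-enoate | CC(=O)/C(C)=C/C(=O)OCc1ccccc1 | intermediate
4 | benzyl (E)-7,7,7-trifluoro-3-methyl-4,6-dioxohept-2-enoate | O=C(CC(=O)/C(C)=C/C(=O)OCc1ccccc1)C(F)(F)F | intermediate
5 | benzyl (E)-5-diazo-3-methyl-4-oxopent-2-enoate | [N-]=[N+]=CC(=O)/C(C)=C/C(=O)OCc1ccccc1 | intermediate
6 | trichloroethylene | ClC=C(Cl)Cl | starting material
7 | dichloroacetylene | ClC#CCl | intermediate
8 | tert-butyl (E)-1,2-dichloroethenyl ether | Cl/C=C(/Cl)OC(C)(C)C | intermediate
9 | tert-butyl chloroethynyl ether | ClC#COC(C)(C)C | intermediate
10 | lithium tert-butoxyacetylide | [Li]C#COC(C)(C)C | intermediate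
11 | tert-butoxyacetylene | C#COC(C)(C)C | intermediate
12 | benzyl (2E)-3-methyl-5-oxopenta-2,4-dienoate | O=C=C/C(C)=C/C(=O)OCc1ccccc1 | intermediate
13 | benzyl (E)-3-(2-tert-butoxy-4-oxocyclobut-2-en-1-yl)but-2-enoate (racemic) | O=C1C=C(OC(C)(C)C)C1/C(C)=C/C(=O)OCc1ccccc1 | intermediate
14 | benzyl (2E,4E)-5-tert-butoxy-3-methyl-7-oxohepta-2,4,6-trienoate (ketene carbon and enoate arm cis on the central double bond) | O=C=C/C(OC(C)(C)C)=C\C(C)=C\C(=O)OCc1ccccc1 | intermediate
15 | benzyl 4-tert-butoxy-2-methyl-6-oxocyclohexa-2,4-diene-1-carboxylate (racemic) | O=C1C=C(OC(C)(C)C)C=C(C)C1C(=O)OCc1ccccc1 | intermediate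
16 | benzyl 4-tert-butoxy-2-hydroxy-6-methylbenzoate | Cc1cc(OC(C)(C)C)cc(O)c1C(=O)OCc1ccccc1 | intermediate
17 | benzyl 2,4-dihydroxy-6-methylbenzoate | Cc1cc(O)cc(O)c1C(=O)OCc1ccccc1 | intermediate
18 | benzyl bromide | BrCc1ccccc1 | starting material
19 | benzyl 2-benzyloxy-4-tert-butoxy-6-methylbenzoate | Cc1cc(OC(C)(C)C)cc(OCc2ccccc2)c1C(=O)OCc1ccccc1 | intermediate
20 | 2-benzyloxy-4-tert-butoxy-6-methylbenzoic acid | Cc1cc(OC(C)(C)C)cc(OCc2ccccc2)c1C(=O)O | intermediate
21 | 3,4,5-trimethoxytoluene | COc1cc(C)cc(OC)c1OC | starting material
22 | 2-bromo-3,4,5-trimethoxytoluene | COc1cc(C)c(Br)c(OC)c1OC | intermediate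
23 | (2,3,4-trimethoxy-6-methylphenyl)lithium | [Li]c1c(C)cc(OC)c(OC)c1OC | intermediate
24 | 2,3,4-trimethoxy-6-methylbenzoic acid | COc1cc(C)c(C(=O)O)c(OC)c1OC | intermediate
25 | 2-benzyloxy-4-tert-butoxy-6-methylbenzoyl chloride | Cc1cc(OC(C)(C)C)cc(OCc2ccccc2)c1C(=O)Cl | intermediate
26 | benzyl 4-[(2-benzyloxy-4-tert-butoxy-6-methylbenzoyl)oxy]-2-hydroxy-6-methylbenzoate | Cc1cc(OC(C)(C)C)cc(OCc2ccccc2)c1C(=O)Oc1cc(C)c(C(=O)OCc2ccccc2)c(O)c1 | intermediate
27 | benzyl 4-[(2-benzyloxy-4-hydroxy-6-methylbenzoyl)oxy]-2-hydroxy-6-methylbenzoate | Cc1cc(O)cc(OCc2ccccc2)c1C(=O)Oc1cc(C)c(C(=O)OCc2ccccc2)c(O)c1 | intermediate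
28 | 2,3,4-trimethoxy-6-methylbenzoyl chloride | COc1cc(C)c(C(=O)Cl)c(OC)c1OC | intermediate
29 | benzyl 4-{[2-benzyloxy-6-methyl-4-(2,3,4-trimethoxy-6-methylbenzoyloxy)benzoyl]oxy}-2-hydroxy-6-methylbenzoate | COc1cc(C)c(C(=O)Oc2cc(C)c(C(=O)Oc3cc(C)c(C(=O)OCc4ccccc4)c(O)c3)c(OCc3ccccc3)c2)c(OC)c1OC | intermediate
30 | 2-hydroxy-4-{[2-hydroxy-6-methyl-4-(2,3,4-trimethoxy-6-methylbenzoyloxy)benzoyl]oxy}-6-methylbenzoic acid (CNP0332884.0) | COc1cc(C)c(C(=O)Oc2cc(C)c(C(=O)Oc3cc(C)c(C(=O)O)c(O)c3)c(O)c2)c(OC)c1OC | target

## Step count and least certain steps

Total: 14 steps. Longest linear sequence: 9 steps (steps 1, 2, 5, 7, 8, 11, 12, 13 and 14, from 1 to 30).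

**Step 5 (key step).** Three processes can erode it.
- Photochemical E-to-Z isomerisation of the enoate in 5 or 12 would let the ketene close onto the ester carbonyl by oxa-6π cyclisation instead of adding the ynol ether.
- Thermal retro-ene fragmentation of residual 11 during the heating stage would acetylate the phenol.
- Secondary photolysis of the salicylate product or dimerisation of the vinylketene can occur if 11 is too dilute.

The supply of 11 from step 4 (volatility, thermal lability) is part of the same exposure. The fallback gives up the ring construction. It sets out from benzyl bromide 18, which alkylates the carboxylate of purchased 2,4-dihydroxy-6-methylbenzoic acid F1 (KHCO3, DMF, rt), and comes back to the route at 17. Part of 17 is then converted into 16 by acid-catalysed addition of its unchelated 4-hydroxyl to isobutene (CF3SO3H cat., CH2Cl2, −78 °C), so that steps 6 to 14 run unchanged.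

**Step 2.** The lithium enolate can add in conjugate fashion to the doubly activated alkene of unreacted 3, and deprotonation at the C3 methyl can compete, both before trifluoroacetylation. The fallback avoids a free enolate. It sets out from 3, which is silylated under soft enolisation (Me3SiOSO2CF3, Et3N, CH2Cl2, 0 °C) to benzyl (E)-3-methyl-4-(trimethylsilyloxy)penta-2,4-dienoate F2. F2 is C-acylated at its terminal carbon with trifluoroacetic anhydride, which comes back to the route at 4; the diazo transfer of step 2 then gives 5.

**Step 11.** The tert-butyl ether can be lost through adventitious acid during activation, the doubly ortho-substituted acid chloride can acylate slowly, and acylation can stray to the chelated hydroxyl. The fallback reverses the order of assembly. It sets out from 20, whose tert-butyl group is removed (CF3CO2H, Et3SiH) to give 2-benzyloxy-4-hydroxy-6-methylbenzoic acid F3. The phenoxide of F3 is acylated in aqueous NaOH–acetone at 0 °C (Schotten–Baumann) with 28, made from 24 as in step 13, to give 2-benzyloxy-6-methyl-4-(2,3,4-trimethoxy-6-methylbenzoyloxy)benzoic acid F4 after acidification. F4 has no acid-labile group, so it is condensed with 17 by trifluoroacetic anhydride in toluene through its mixed trifluoroacetic anhydride F5, and the route is rejoined at 29, bypassing steps 12 and 13.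

**Step 13.** Free phenoxide and DMAP can transfer acyl groups between the depside esters, the hindered acid chloride can react slowly, and over-acylation at the ring C hydroxyl is possible. The fallback works without base and without an acid chloride. It sets out from 24 and 27, which are condensed with trifluoroacetic anhydride in toluene at rt through 2,3,4-trimethoxy-6-methylbenzoic trifluoroacetic anhydride F6, an acylium-type acylation under acid in which no phenoxide is present, and comes back at 29.

**Step 8.** Acyl–oxygen hydrolysis between two ortho substituents can be slow, and prolonged heating or a careless acidification leads to decarboxylation or loss of the tert-butyl group. The fallback replaces hydrolysis by chemoselective hydrogenolysis. It sets out from 19, whose benzyl ester is cleaved with H2 over Pd/C in the presence of 2,2'-bipyridyl, an additive that suppresses hydrogenolysis of phenolic benzyl ethers, and comes back at 20; this fallback makes no new compound (F0).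

## Further compounds

F1 | step 5 | 2,4-dihydroxy-6-methylbenzoic acid | Cc1cc(O)cc(O)c1C(=O)O
F2 | step 2 | benzyl (E)-3-methyl-4-(trimethylsilyloxy)penta-2,4-dienoate | C=C(O[Si](C)(C)C)/C(C)=C/C(=O)OCc1ccccc1
F3 | step 11 | 2-benzyloxy-4-hydroxy-6-methylbenzoic acid | Cc1cc(O)cc(OCc2ccccc2)c1C(=O)O
F4 | step 11 | 2-benzyloxy-6-methyl-4-(2,3,4-trimethoxy-6-methylbenzoyloxy)benzoic acid | COc1cc(C)c(C(=O)Oc2cc(C)c(C(=O)O)c(OCc3ccccc3)c2)c(OC)c1OC
F5 | step 11 | 2-benzyloxy-6-methyl-4-(2,3,4-trimethoxy-6-methylbenzoyloxy)benzoic trifluoroacetic anhydride | COc1cc(C)c(C(=O)Oc2cc(C)c(C(=O)OC(=O)C(F)(F)F)c(OCc3ccccc3)c2)c(OC)c1OC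
F6 | step 13 | 2,3,4-trimethoxy-6-methylbenzoic trifluoroacetic anhydride | COc1cc(C)c(C(=O)OC(=O)C(F)(F)F)c(OC)c1OC
F0 | step 8 | none | none
A1 | alternative 1 | benzyl 2-hydroxy-4-{[2-(methoxymethoxy)-6-methyl-4-(2,3,4-trimethoxy-6-methylbenzoyloxy)benzoyl]oxy}-6-methylbenzoate | COc1cc(C)c(C(=O)Oc2cc(C)c(C(=O)Oc3cc(C)c(C(=O)OCc4ccccc4)c(O)c3)c(OCOC)c2)c(OC)c1OC
A2 | alternative 1 | 4-bromo-3-(methoxymethoxy)-5-methylphenyl 2,3,4-trimethoxy-6-methylbenzoate | COc1cc(C)c(C(=O)Oc2cc(C)c(Br)c(OCOC)c2)c(OC)c1OC
A3 | alternative 1 | carbon monoxide | [C-]#[O+]
A4 | alternative 2 | benzyl trans-6-methyl-2,4-dioxocyclohexane-1-carboxylate (racemic, one enantiomer drawn) | C[C@@H]1CC(=O)CC(=O)[C@H]1C(=O)OCc1ccccc1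
A5 | alternative 2 | benzyl acetoacetate | CC(=O)CC(=O)OCc1ccccc1
A6 | alternative 2 | benzyl crotonate | C/C=C/C(=O)OCc1ccccc1
A7 | alternative 3 | benzyl 2-benzyloxy-4-{[2-benzyloxy-4-(2,4-dihydroxy-3-methoxy-6-methylbenzoyloxy)-6-methylbenzoyl]oxy}-6-methylbenzoate | COc1c(O)cc(C)c(C(=O)Oc2cc(C)c(C(=O)Oc3cc(C)c(C(=O)OCc4ccccc4)c(OCc4ccccc4)c3)c(OCc3ccccc3)c2)c1O
A8 | alternative 3 | 1,2-dimethoxy-1,3-bis(trimethylsilyloxy)buta-1,3-diene | COC(O[Si](C)(C)C)=C(OC)C(=C)O[Si](C)(C)C
A9 | alternative 3 | benzyl 2-benzyloxy-4-{[2-benzyloxy-4-(but-2-ynoyloxy)-6-methylbenzoyl]oxy}-6-methylbenzoate | CC#CC(=O)Oc1cc(C)c(C(=O)Oc2cc(C)c(C(=O)OCc3ccccc3)c(OCc3ccccc3)c2)c(OCc2ccccc2)c1
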